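One addition, a single reagent spent on a substrate unit, is the unit I count in: single product holds one, bis adduct two, tris adduct 3.

| setting | red | teal | green | flask |
|---|---|---|---|---|
| substrate | 0.10 M | 0.10 M | 0.20 M | 0.10 M |
| reagent | 0.075 M | 0.30 M | 0.15 M | 0.150 M |
| remark | run made earlier | run made earlier | run made earlier |  |
| time |  |  |  | 4.0 d |

- red (time / d: substrate / %, single product / %, bis adduct / %): 0.208: 45.3, 32.6, 2.3; 0.625: 39.6, 30.5, 2.2; 1.04: 38.7, 30.4, 1.3; 1.67: 39.4, 28.6, 1.6; 2.50: 38.9, 29.1, 2.4; 3.00: 39.4, 28.9, 2.8
- teal (time / d: substrate / %, single product / %, bis adduct / %): 0.250: 0.7, 33.1, 1.4; 0.417: 0, 19.7, 2.3; 0.625: 0.5, 5.8, 1.3; 1.25: 0.7, 1.9, 1.3; 2.08: 0.1, 1.5, 0.7; 3.00: 0.3, 0.3, 0.4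
- green (time / d: substrate / %, single product / %, bis adduct / %): 0.625: 40.2, 40.6, 1.4; 1.25: 39.3, 41.9, 0.4; 2.08: 39.2, 41.3, 2.5; 2.50: 39.9, 41.8, 1.5; 3.00: 39.9, 41.6, 2.8

(readings scatter by 0.5 percentage points)

- a reading or a percentage of single product counts all its forms, free or not

- amount of substrate at 4.0 d, in percent of the substrate charged
- amount of single product at 4.0 d, in percent of the substrate charged
- amount of bis adduct at 4.0 d, in percent of the substrate charged
- amount of tris adduct at 4.0 d, in percent of the substrate charged

The readings form a ladder of times. On the first rung substrate goes: in teal it reads 0.7 % at 0.250 d. On the second, single product goes, and teal reads 5.8 % at 0.625 d. The third rung is a stall: red substrate reads 38.7 % at 1.04 d and 39.4 % at 3.00 d. The red stall arrives earlier than the flask's 4.0 d, so I read the flask as an end state, and an end state is a count. For the flask it is 1.50, which I call the turnover count, reagent charged per substrate charged.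

I test it on red, taking reagent as the limiting reagent there. At the last reading 28.9 % of the substrate is out of sight, and it must hold 0.405 additions. That reads as 1.40 each, fewer than 3, so something unseen besides tris adduct is holding substrate.

The forecast prints 1 % substrate, 50 % single product, 2 % bis adduct and 40 % tris adduct, and says “Tris adduct is the remainder”. My count differs: that single product and bis adduct leave 0.960 additions, room for 32.0 % tris adduct, and less if the unseen form takes a share.

The flask gives 5.30 % substrate, 44.1 % single product, 1.84 % bis adduct and 26.7 % tris adduct, with 22.1 % as isomer of the product.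

substrate + reagent → single product + by-product (k = 0.0954 M⁻¹ min⁻¹); reagent + single product → bis adduct + by-product (k = 0.117 M⁻¹ min⁻¹); reagent + bis adduct → tris adduct + by-product (k = 0.387 M⁻¹ min⁻¹); crystals ⇌ single product, rate k4*(cs4 - [single product]) while solid is left; crystals form when [single product] > cs4 (solubility = 6.10 mM, k = 0.0615 min⁻¹); single product ⇌ isomer of the product (K = 3.62, k = 0.00974 min⁻¹) Reagent found in single product, bis adduct and tris adduct comes to 1.28 equiv; with one addition in each isomer the sum reaches 1.50 against a turnover count of 1.50. The neighbour flask charged with 0.090 M of reagent has a turnover count of 0.900, and its additions, counted the same way, sum to 0.900, with tris adduct at 9.35 %.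

The earlier runs and the new flask are simulated on assumed constants; noise was put on by code.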